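**Plan**

1. Retrosynthetic cuts: the two angelate C–O bonds (C6 ester, then C3 ester) and the C1/C10 oxirane first; then C2–C3 is cut while C3–C8 is re-formed, which contracts the ten-membered ring to a six-membered 2-acyl ketone; then C8–C9, the C4/C5 oxirane and the C6–O bond.
2. Enabling feature: ring atoms C3–C8 (carbonyl-level C3, methyl-bearing C4, C5, oxygenated C6, isopropenyl-bearing C7, C8) are a carvone ring. C9–C10–C1–C2 is a 2-methylbut-2-enoyl unit lodged between its carbonyl carbon C3 and α′-carbon C8, so C3 and C9 are 1,5-dicarbonyl partners across the C2 methylene.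
3. Forward order: (S)-carvone gives the six-membered ring (C6–OH, cis C4–C5 oxirane); C8 receives the acyl chain and a sulfur blocking group; dienolate addition/fragmentation makes C2–C3 and turns the six- into the ten-membered ring; then reduction, desulfurisation, second oxirane, and the two esters one at a time (C3, then C6 after desilylation).
4. Stereochemistry: C7 from (S)-carvone; C6 and the C4–C5 oxirane by substrate control on the six-membered ring; both cis ring fusions because each double bond is born inside a six-membered ring; C3 by reagent-controlled CBS reduction; C1/C10 by hydroxyl-directed epoxidation.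

Key step: step 8

Remark (assumption on the structure): locants C1–C15 are germacrane numbers (C7 carries the isopropenyl group C11–C13, C9 is the ketone, C14 and C15 are the methyls on C10 and C4). The SMILES is read as having both oxiranes cis-fused to the ten-membered ring (C2/C9 and C3/C6 on the same side), i.e. derived from Z ring olefins.

**Step 1**
Reactants: 1 (S)-(+)-carvone
Product: 2 tert-butyldimethyl{[(5R)-2-methyl-5-(prop-1-en-2-yl)cyclohexa-1,3-dien-1-yl]oxy}silane
Conditions: KN(SiMe3)2 (0.95 equiv), THF, −78 to 0 °C, 1 h; then t-BuMe2SiCl, −78 °C to rt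
Reagents that add atoms: tert-butyldimethylsilyl chloride, CC(C)(C)[Si](C)(C)Cl
Why: With a slight deficit of base the kinetic α′-enolate should equilibrate by proton transfer to the more stable, linearly conjugated γ-dienolate, whose O-silylation (thermodynamic silyl dienol ether formation) leaves the C7 stereocentre untouched.

**Step 2**
Reactants: 2 tert-butyldimethyl{[(5R)-2-methyl-5-(prop-1-en-2-yl)cyclohexa-1,3-dien-1-yl]oxy}silane
Product: 3 (4R,5S)-4-hydroxy-2-methyl-5-(prop-1-en-2-yl)cyclohex-2-en-1-one (trans-4-hydroxycarvone)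
Conditions: mCPBA (1.0 equiv), CH2Cl2, −30 °C; then 10% aq. citric acid, THF, 0 °C
Reagents that add atoms: 3-chloroperbenzoic acid (mCPBA), O=C(OO)c1cccc(Cl)c1
Why: Vinylogous Rubottom oxidation, in which the peracid should attack the electron-rich diene at its γ,δ-double bond (the α-carbon is fully substituted) from the face anti to the neighbouring isopropenyl group, so that collapse of the epoxide and loss of silicon give the trans γ-hydroxy enone and set C6.

**Step 3**
Reactants: 3 (4R,5S)-4-hydroxy-2-methyl-5-(prop-1-en-2-yl)cyclohex-2-en-1-one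
Product: 4 (1S,4S,5S,6S)-5-hydroxy-1-methyl-4-(prop-1-en-2-yl)-7-oxabicyclo[4.1.0]heptan-2-one
Conditions: t-BuOOH, benzyltrimethylammonium hydroxide (cat.), THF, 0 °C
Reagents that add atoms: tert-butyl hydroperoxide, CC(C)(C)OO
Why: Weitz–Scheffer epoxidation of the enone, in which the peroxide anion should add axially to C5 anti to the isopropenyl group (as in carvone to carvone oxide) and is also guided by hydrogen bonding to the C6 hydroxyl on that same face, giving the cis-fused C4–C5 oxirane syn to OH and anti to isopropenyl.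

**Step 4**
Reactants: 4 (1S,4S,5S,6S)-5-hydroxy-1-methyl-4-(prop-1-en-2-yl)-7-oxabicyclo[4.1.0]heptan-2-one
Product: 5 (1S,4S,5S,6S)-5-[(tert-butyldimethylsilyl)oxy]-1-methyl-4-(prop-1-en-2-yl)-7-oxabicyclo[4.1.0]heptan-2-one
Conditions: t-BuMe2SiCl, imidazole, DMF, rt
Reagents that add atoms: tert-butyldimethylsilyl chloride, CC(C)(C)[Si](C)(C)Cl
Why: Standard silylation of the secondary alcohol, which keeps the C6 oxygen from forming an alkoxide next to the oxirane in the strongly basic steps that follow.

**Step 5**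
Reactants: 5 (1S,4S,5S,6S)-5-[(tert-butyldimethylsilyl)oxy]-1-methyl-4-(prop-1-en-2-yl)-7-oxabicyclo[4.1.0]heptan-2-one; 6 (E)-2-methylbut-2-enal (tiglaldehyde)
Product: 7 (1S,4S,5S,6S)-5-[(tert-butyldimethylsilyl)oxy]-3-[(E)-1-hydroxy-2-methylbut-2-en-1-yl]-1-methyl-4-(prop-1-en-2-yl)-7-oxabicyclo[4.1.0]heptan-2-one (epimers at C8 and C9 of the later numbering)
Conditions: LiN(i-Pr)2, THF, −78 °C; then 6; AcOH, −78 °C
Reagents that add atoms: none
Why: Lithium enolate aldol addition, for which C8 is the only enolisable position because C4 is quaternary, and the enolate adds 1,2 to the enal; the two new stereocentres are erased in steps 6 to 8.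

**Step 6**
Reactants: 7 aldol adduct
Product: 8 (1S,4S,5S,6S)-5-[(tert-butyldimethylsilyl)oxy]-1-methyl-3-[(E)-2-methylbut-2-enoyl]-4-(prop-1-en-2-yl)-7-oxabicyclo[4.1.0]heptan-2-one (enolised 1,3-diketone)
Conditions: Dess–Martin periodinane, CH2Cl2, 0 °C to rt
Reagents that add atoms: none
Why: Dess–Martin oxidation of the secondary allylic alcohol should give the 1,3-diketone without touching the oxirane, the silyl ether or the olefins.

**Step 7**
Reactants: 8 1,3-diketone
Product: 9 (1S,4S,5S,6S)-5-[(tert-butyldimethylsilyl)oxy]-1-methyl-3-[(E)-2-methylbut-2-enoyl]-3-(phenylsulfanyl)-4-(prop-1-en-2-yl)-7-oxabicyclo[4.1.0]heptan-2-one (configuration at the sulfur-bearing carbon C8 open)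
Conditions: N-(phenylthio)succinimide, Et3N (cat.), CH2Cl2, 0 °C to rt
Reagents that add atoms: N-(phenylthio)succinimide, O=C1CCC(=O)N1Sc1ccccc1
Why: Electrophilic C-sulfenylation of the 1,3-diketone at its central carbon makes C8 quaternary, which prevents diketonate formation, keeps the C3 carbonyl electrophilic and later stabilises the C8 carbanion; the C8 configuration is of no consequence.

**Step 8**
Reactants: 9 sulfenylated 2-acyl ketone
Product: 12 (1(10)Z,4S,5S,6S,7S)-6-[(tert-butyldimethylsilyl)oxy]-4,5-epoxy-8-(phenylsulfanyl)germacra-1(10),11-diene-3,9-dione, via potassium dienolate 10 (not isolated), via bicyclic potassium alkoxide 11 (not isolated)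
Conditions: KN(SiMe3)2 (1.2 equiv), 18-crown-6, THF (0.05 M), −78 to −20 °C; then AcOH
Reagents that add atoms: none
Why: Proposed new method: KN(SiMe3)2 can remove only a γ-proton of the 2-methylbut-2-enoyl group (C8 and C4 are quaternary), and the γ-carbon C2 of dienolate 10 should add to the C3 ketone (vinylogous aldol, 6-(enolendo)-exo-trig) to close a six-membered ring in alkoxide 11; retro-aldol (retro-Claisen-type) cleavage of C3–C8 then releases a C8 carbanion stabilised by the C9 carbonyl and by sulfur, so that C9–C10–C1–C2 is inserted into the carvone ring. The closest known reactions are the carbanion-triggered addition–fragmentation ring enlargements of α-blocked cyclic β-dicarbonyl and α-nitro ketones, their radical counterpart the Dowd–Beckwith ring expansion, and the vinylogous aldol reaction. The only ring closed directly is the six-membered one; the ten-membered ring is unveiled by fragmentation, driven by the change from a weakly stabilised dienolate to the sulfur-stabilised enolate and then the vinylogous 1,5-diketonate. No lasting stereocentre is created (C3 returns to a carbonyl, C8 is cleared in step 11, C4–C7 are untouched), but the C1=C10 double bond is formed inside the six-membered ring of 11 and is therefore Z whatever the E, Z or β,γ composition of the acyl group, which makes the step stereoconvergent. The selectivity needed is γ-carbon attack on C3 (α-attack would need a four-membered ring, intramolecular sulfenyl transfer an endocyclic substitution at sulfur) and fragmentation in preference to dehydration, both favoured by the aprotic potassium alkoxide.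

**Step 9**
Reactants: 12 ring-expanded diketone
Product: 13 (1(10)Z,3S,4R,5S,6S,7S)-6-[(tert-butyldimethylsilyl)oxy]-4,5-epoxy-8-(phenylsulfanyl)germacra-1(10),11-diene-3,9-diol (epimers at C8 and C9)
Conditions: (R)-1-methyl-3,3-diphenyltetrahydro-1H,3H-pyrrolo[1,2-c][1,3,2]oxazaborole [(R)-Me-CBS, 0.3 equiv], catecholborane (3 equiv), toluene, −78 to −40 °C; then MeOH, aqueous work-up
Reagents that add atoms: none
Why: Corey–Bakshi–Shibata reduction, in which C3 is flanked by a methylene (small) and the fully substituted oxirane carbon C4 (large), so the (R)-catalyst should deliver hydride under reagent control to give the 3S carbinol, while the C9 enone is reduced as well to an allylic alcohol of no stereochemical consequence.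

**Step 10**
Reactants: 13 diol
Product: 14 (1(10)Z,3S,4R,5S,6S,7S)-6-[(tert-butyldimethylsilyl)oxy]-4,5-epoxy-3-hydroxy-8-(phenylsulfanyl)germacra-1(10),11-dien-9-one (C8 epimers)
Conditions: MnO2 (excess), CH2Cl2, rt
Reagents that add atoms: none
Why: Chemoselective allylic oxidation, since MnO2 should return only the allylic C9 alcohol to the enone and leave the non-allylic C3 carbinol untouched.

**Step 11**
Reactants: 14 α-phenylsulfanyl enone
Product: 15 (1(10)Z,3S,4R,5S,6S,7S)-6-[(tert-butyldimethylsilyl)oxy]-4,5-epoxy-3-hydroxygermacra-1(10),11-dien-9-one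
Conditions: SmI2 (2.5 equiv), THF–MeOH, −78 °C
Reagents that add atoms: none
Why: Reductive cleavage of the α-heteroatom-substituted ketone by SmI2 (samarium enolate, then protonation at C8) removes the blocking group; it is placed here because the C3 carbonyl of 12, an α,β-epoxy ketone, would itself be cleaved by this reagent.

**Step 12**
Reactants: 15 hydroxy enone
Product: 16 (1R,3S,4R,5S,6S,7S,10R)-6-[(tert-butyldimethylsilyl)oxy]-1,10:4,5-diepoxy-3-hydroxygermacr-11-en-9-one
Conditions: t-BuOOH, 1,8-diazabicyclo[5.4.0]undec-7-ene, toluene, 0 °C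
Reagents that add atoms: tert-butyl hydroperoxide, CC(C)(C)OO
Why: Weitz–Scheffer epoxidation of the (Z)-enone, in which the ring should hold C2 and C9 cis through the addition–closure sequence so that the cis-fused oxirane results, while hydrogen bonding of the peroxide to the free homoallylic C3 hydroxyl directs attack at C1 to the face syn to that hydroxyl (1R,10R).

**Step 13**
Reactants: 16 bis-epoxide with free C3 hydroxyl; 17 angelic acid [(Z)-2-methylbut-2-enoic acid]
Product: 18 (1R,3S,4R,5S,6S,7S,10R)-6-[(tert-butyldimethylsilyl)oxy]-1,10:4,5-diepoxy-9-oxogermacr-11-en-3-yl (Z)-2-methylbut-2-enoate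
Conditions: 17, 2,4,6-trichlorobenzoyl chloride, Et3N, toluene, rt; then 16, 80 °C
Reagents that add atoms: none
Why: Yamaguchi-type esterification through the mixed 2,4,6-trichlorobenzoic anhydride, run without 4-(dimethylamino)pyridine so that the (Z)-2-methylbut-2-enoate is not isomerised to the tiglate, should acylate the only free hydroxyl (C3) with retention, since the C3–O bond is not touched.

**Step 14**
Reactants: 18 C3 angelate silyl ether
Product: 19 (1R,3S,4R,5S,6S,7S,10R)-1,10:4,5-diepoxy-6-hydroxy-9-oxogermacr-11-en-3-yl (Z)-2-methylbut-2-enoate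
Conditions: Bu4NF, AcOH, THF, 0 °C to rt
Reagents that add atoms: none
Why: Fluoride cleavage of the silyl ether, buffered with acetic acid so that no free alkoxide can open the neighbouring oxiranes or cleave or shift the C3 ester, should unveil the C6 hydroxyl.

**Step 15**
Reactants: 19 C3 angelate with free C6 hydroxyl; 17 angelic acid [(Z)-2-methylbut-2-enoic acid]
Product: 20 (1R,3S,4R,5S,6S,7S,10R)-1,10:4,5-diepoxy-9-oxogermacr-11-ene-3,6-diyl bis[(Z)-2-methylbut-2-enoate] (target)
Conditions: 17, 2,4,6-trichlorobenzoyl chloride, Et3N, toluene, rt; then 19, 80 °C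
Reagents that add atoms: none
Why: A second Yamaguchi-type esterification through the mixed 2,4,6-trichlorobenzoic anhydride, again without 4-(dimethylamino)pyridine to keep the Z geometry of both esters, should acylate the remaining C6 hydroxyl with retention.

**Compound list**

1 | (S)-(+)-carvone, (5S)-2-methyl-5-(prop-1-en-2-yl)cyclohex-2-en-1-one | C=C(C)[C@@H]1CC(=O)C(C)=CC1 | starting material
2 | tert-butyldimethyl{[(5R)-2-methyl-5-(prop-1-en-2-yl)cyclohexa-1,3-dien-1-yl]oxy}silane | C=C(C)[C@@H]1CC(O[Si](C)(C)C(C)(C)C)=C(C)C=C1 | intermediate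
3 | (4R,5S)-4-hydroxy-2-methyl-5-(prop-1-en-2-yl)cyclohex-2-en-1-one | C=C(C)[C@@H]1CC(=O)C(C)=C[C@H]1O | intermediate
4 | (1S,4S,5S,6S)-5-hydroxy-1-methyl-4-(prop-1-en-2-yl)-7-oxabicyclo[4.1.0]heptan-2-one | C=C(C)[C@@H]1CC(=O)[C@@]2(C)O[C@H]2[C@H]1O | intermediate
5 | (1S,4S,5S,6S)-5-[(tert-butyldimethylsilyl)oxy]-1-methyl-4-(prop-1-en-2-yl)-7-oxabicyclo[4.1.0]heptan-2-one | C=C(C)[C@@H]1CC(=O)[C@@]2(C)O[C@H]2[C@H]1O[Si](C)(C)C(C)(C)C | intermediate
6 | (E)-2-methylbut-2-enal (tiglaldehyde) | C/C=C(\C)C=O | starting material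
7 | (1S,4S,5S,6S)-5-[(tert-butyldimethylsilyl)oxy]-3-[(E)-1-hydroxy-2-methylbut-2-en-1-yl]-1-methyl-4-(prop-1-en-2-yl)-7-oxabicyclo[4.1.0]heptan-2-one (epimers at the two new centres) | C=C(C)[C@@H]1C(C(O)/C(C)=C/C)C(=O)[C@@]2(C)O[C@H]2[C@H]1O[Si](C)(C)C(C)(C)C | intermediate
8 | (1S,4S,5S,6S)-5-[(tert-butyldimethylsilyl)oxy]-1-methyl-3-[(E)-2-methylbut-2-enoyl]-4-(prop-1-en-2-yl)-7-oxabicyclo[4.1.0]heptan-2-one | C=C(C)[C@@H]1C(C(=O)/C(C)=C/C)C(=O)[C@@]2(C)O[C@H]2[C@H]1O[Si](C)(C)C(C)(C)C | intermediate
9 | (1S,4S,5S,6S)-5-[(tert-butyldimethylsilyl)oxy]-1-methyl-3-[(E)-2-methylbut-2-enoyl]-3-(phenylsulfanyl)-4-(prop-1-en-2-yl)-7-oxabicyclo[4.1.0]heptan-2-one | C=C(C)[C@@H]1C(Sc3ccccc3)(C(=O)/C(C)=C/C)C(=O)[C@@]2(C)O[C@H]2[C@H]1O[Si](C)(C)C(C)(C)C | intermediate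
10 | potassium dienolate of 9, γ-deprotonated at C2 (not isolated) | C=C(C)[C@@H]1C(Sc3ccccc3)(C([O-])=C(C)C=C)C(=O)[C@@]2(C)O[C@H]2[C@H]1O[Si](C)(C)C(C)(C)C.[K+] | intermediate
11 | bicyclic potassium alkoxide with the C2–C3 bond formed and C3–C8 still intact (not isolated) | C=C(C)[C@@H]1C2(Sc3ccccc3)C(=O)C(C)=CCC2([O-])[C@@]2(C)O[C@H]2[C@H]1O[Si](C)(C)C(C)(C)C.[K+] | intermediate
12 | (1(10)Z,4S,5S,6S,7S)-6-[(tert-butyldimethylsilyl)oxy]-4,5-epoxy-8-(phenylsulfanyl)germacra-1(10),11-diene-3,9-dione (C8 epimers) | C=C(C)[C@@H]1C(Sc3ccccc3)C(=O)/C(C)=C\CC(=O)[C@@]2(C)O[C@H]2[C@H]1O[Si](C)(C)C(C)(C)C | intermediate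
13 | (1(10)Z,3S,4R,5S,6S,7S)-6-[(tert-butyldimethylsilyl)oxy]-4,5-epoxy-8-(phenylsulfanyl)germacra-1(10),11-diene-3,9-diol (C8 and C9 epimers) | C=C(C)[C@@H]1C(Sc3ccccc3)C(O)/C(C)=C\C[C@H](O)[C@@]2(C)O[C@H]2[C@H]1O[Si](C)(C)C(C)(C)C | intermediate
14 | (1(10)Z,3S,4R,5S,6S,7S)-6-[(tert-butyldimethylsilyl)oxy]-4,5-epoxy-3-hydroxy-8-(phenylsulfanyl)germacra-1(10),11-dien-9-one (C8 epimers) | C=C(C)[C@@H]1C(Sc3ccccc3)C(=O)/C(C)=C\C[C@H](O)[C@@]2(C)O[C@H]2[C@H]1O[Si](C)(C)C(C)(C)C | intermediate
15 | (1(10)Z,3S,4R,5S,6S,7S)-6-[(tert-butyldimethylsilyl)oxy]-4,5-epoxy-3-hydroxygermacra-1(10),11-dien-9-one | C=C(C)[C@@H]1CC(=O)/C(C)=C\C[C@H](O)[C@@]2(C)O[C@H]2[C@H]1O[Si](C)(C)C(C)(C)C | intermediate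
16 | (1R,3S,4R,5S,6S,7S,10R)-6-[(tert-butyldimethylsilyl)oxy]-1,10:4,5-diepoxy-3-hydroxygermacr-11-en-9-one | C=C(C)[C@@H]1CC(=O)[C@]2(C)O[C@@H]2C[C@H](O)[C@@]3(C)O[C@H]3[C@H]1O[Si](C)(C)C(C)(C)C | intermediate
17 | angelic acid, (Z)-2-methylbut-2-enoic acid | C/C=C(/C)C(=O)O | starting material
18 | (1R,3S,4R,5S,6S,7S,10R)-6-[(tert-butyldimethylsilyl)oxy]-1,10:4,5-diepoxy-9-oxogermacr-11-en-3-yl (Z)-2-methylbut-2-enoate | C=C(C)[C@@H]1CC(=O)[C@]2(C)O[C@@H]2C[C@H](OC(=O)/C(C)=C\C)[C@@]3(C)O[C@H]3[C@H]1O[Si](C)(C)C(C)(C)C | intermediate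
19 | (1R,3S,4R,5S,6S,7S,10R)-1,10:4,5-diepoxy-6-hydroxy-9-oxogermacr-11-en-3-yl (Z)-2-methylbut-2-enoate | C=C(C)[C@@H]1CC(=O)[C@]2(C)O[C@@H]2C[C@H](OC(=O)/C(C)=C\C)[C@@]3(C)O[C@H]3[C@H]1O | intermediate
20 | (1R,3S,4R,5S,6S,7S,10R)-1,10:4,5-diepoxy-9-oxogermacr-11-ene-3,6-diyl bis[(Z)-2-methylbut-2-enoate] | C=C(C)[C@@H]1CC(=O)[C@]2(C)O[C@@H]2C[C@H](OC(=O)/C(C)=C\C)[C@@]2(C)O[C@H]2[C@H]1OC(=O)/C(C)=C\C | target

**Totals**

Total step count: 15. Longest linear sequence: 15 steps, from (S)-carvone 1; compounds 6 and 17 are bought and enter directly.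

**Steps most likely to fail**

Step 8 (ring expansion). The dienolate may be consumed by proton transfer or intermolecular sulfenyl transfer before it adds to the hindered C3 carbonyl, or the alkoxide may revert instead of fragmenting. The fallback uses known chemistry, sets out from 9 and returns at 12; it separates bond formation from fragmentation. Deprotonation of 9 with KN(SiMe3)2 in the presence of Me3SiCl (THF, −78 °C) should trap the dienolate as the trimethylsilyl dienol ether F1. A BF3·OEt2-promoted intramolecular vinylogous Mukaiyama aldol addition to the C3 ketone (CH2Cl2, −78 °C) should then give the isolable bicyclic ketol F2. Treatment of F2 with KH and 18-crown-6 in THF at 0 °C (alkoxide retro-aldol fragmentation) should open it to 12.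

Step 1 (with step 2). Enolisation may occur at the α′-methylene and give the cross-conjugated silyl enol ether, or oxygen transfer in step 2 may go to the α- instead of the γ-carbon. The fallback sets out from 1 and returns at 3 without any dienolate. H2O2/NaOH in MeOH at 0 °C should give (S)-carvone oxide F3 (oxirane anti to isopropenyl). NaBH4/CeCl3 should reduce the ketone to the epoxy alcohol F4. Sodium phenylselenide [(PhSe)2, NaBH4, EtOH] should open the oxirane at the less substituted carbon to the hydroxy selenide F5. H2O2 oxidation and selenoxide syn-elimination, which can only go toward C6, should give the allylic diol F6. Dess–Martin oxidation of the secondary alcohol should give the tertiary α-hydroxy β,γ-enone F7. Re2O7 (cat.) in Et2O should then move the tertiary allylic hydroxyl suprafacially to C6, driven by conjugation, to give 3 with the hydroxyl trans to isopropenyl.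

Step 12 (second oxirane). Facial selectivity on the flexible ten-membered enone may be poor, or the cis ring fusion may be lost by bond rotation in the peroxy enolate. The fallback sets out from 15 and returns at 16; it replaces the stepwise nucleophilic epoxidation by a concerted, hydroxyl-directed one. Et3SiCl/imidazole should give the C3 triethylsilyl ether F8. (R)-Me-CBS with catecholborane should reduce the enone (alkenyl large, methylene small) to the 9S allylic alcohol F9. VO(acac)2/t-BuOOH in CH2Cl2 should epoxidise C1=C10 stereospecifically and cis to the C9 hydroxyl, as expected for medium-ring (Z)-allylic alcohols, to give the epoxy alcohol F10. Dess–Martin oxidation should give the epoxy ketone F11. HF·pyridine buffered with excess pyridine in THF at 0 °C should then cleave the triethylsilyl ether alone, the secondary tert-butyldimethylsilyl ether being much slower to react, to give 16.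

**Further compounds**

F1 | step 8 | trimethylsilyl dienol ether of 9 (2-silyloxy-1,3-diene on C8) | C=C(C)[C@@H]1C(Sc3ccccc3)(C(O[Si](C)(C)C)=C(C)C=C)C(=O)[C@@]2(C)O[C@H]2[C@H]1O[Si](C)(C)C(C)(C)C
F2 | step 8 | bicyclic ketol, tertiary alcohol at C3 with the C2–C3 and C3–C8 bonds both present | C=C(C)[C@@H]1C2(Sc3ccccc3)C(=O)C(C)=CCC2(O)[C@@]2(C)O[C@H]2[C@H]1O[Si](C)(C)C(C)(C)C
F3 | step 1 | (1S,4S,6S)-1-methyl-4-(prop-1-en-2-yl)-7-oxabicyclo[4.1.0]heptan-2-one (carvone oxide) | C=C(C)[C@@H]1CC(=O)[C@@]2(C)O[C@H]2C1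
F4 | step 1 | (1R,4R,6S)-1-methyl-4-(prop-1-en-2-yl)-7-oxabicyclo[4.1.0]heptan-2-ol (carbinol epimers) | C=C(C)[C@@H]1CC(O)[C@@]2(C)O[C@H]2C1
F5 | step 1 | 2-methyl-3-(phenylselanyl)-5-(prop-1-en-2-yl)cyclohexane-1,2-diol, tertiary hydroxyl anti to selenium and trans to isopropenyl | C=C(C)[C@@H]1CC(O)[C@@](C)(O)[C@H]([Se]c2ccccc2)C1
F6 | step 1 | 2-methyl-5-(prop-1-en-2-yl)cyclohex-3-ene-1,2-diol, tertiary hydroxyl trans to isopropenyl | C=C(C)[C@@H]1CC(O)[C@@](C)(O)C=C1
F7 | step 1 | 2-hydroxy-2-methyl-5-(prop-1-en-2-yl)cyclohex-3-en-1-one, hydroxyl trans to isopropenyl | C=C(C)[C@@H]1CC(=O)[C@@](C)(O)C=C1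
F8 | step 12 | 3-O-triethylsilyl ether of 15 | C=C(C)[C@@H]1CC(=O)/C(C)=C\C[C@H](O[Si](CC)(CC)CC)[C@@]2(C)O[C@H]2[C@H]1O[Si](C)(C)C(C)(C)C
F9 | step 12 | (9S)-allylic alcohol from F8 | C=C(C)[C@@H]1C[C@H](O)/C(C)=C\C[C@H](O[Si](CC)(CC)CC)[C@@]2(C)O[C@H]2[C@H]1O[Si](C)(C)C(C)(C)C
F10 | step 12 | (1R,9S,10S)-1,10-epoxy alcohol from F9, oxirane cis to the C9 hydroxyl | C=C(C)[C@@H]1C[C@H](O)[C@]2(C)O[C@@H]2C[C@H](O[Si](CC)(CC)CC)[C@@]3(C)O[C@H]3[C@H]1O[Si](C)(C)C(C)(C)C
F11 | step 12 | 3-O-triethylsilyl ether of 16 | C=C(C)[C@@H]1CC(=O)[C@]2(C)O[C@@H]2C[C@H](O[Si](CC)(CC)CC)[C@@]3(C)O[C@H]3[C@H]1O[Si](C)(C)C(C)(C)C
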